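**Retrosynthetic overview**
1. Target 6 is (2S)-3'-hydroxy-4',5',7,8-tetramethoxyflavanone; both benzene rings are bought and only the pyranone (C) ring is built.
2. O1–C2 disconnection: enantioselective 6-endo oxa-Michael closure of the free-phenol 2'-hydroxychalcone 4, a small-molecule version of the chalcone isomerase step. It forms the ring and sets C2 (S) in one event, with no protecting or activating group.
3. Cα=Cβ disconnection of 4: Claisen–Schmidt condensation of acetophenone 1 with the unprotected aldehyde 2.
4. Ring order: A and B rings preformed, C ring closed last.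

Assumption: 1 and 2 are bought as catalogue compounds, and the quinidine-derived catalyst is taken to give the (2S) product (I could not fix the sense of induction from memory; check by chiral HPLC/CD on the first run and use the quinine-derived pseudoenantiomer if it is reversed).

**Step 1**
Reactants: 1 2'-hydroxy-3',4'-dimethoxyacetophenone; 2 3-hydroxy-4,5-dimethoxybenzaldehyde
Product: 4 (E)-1-(2-hydroxy-3,4-dimethoxyphenyl)-3-(3-hydroxy-4,5-dimethoxyphenyl)prop-2-en-1-one, via aldol adduct 3 (not isolated)
Conditions: KOH (50% aq, 8 equiv), EtOH, 0 °C → rt, 36 h, N2; then cold 2 M HCl to pH 3; recryst. EtOH (must be free of racemic flavanone before step 2)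
Reagents that add atoms: none
Why: Claisen–Schmidt (crossed aldol) condensation, in which the methyl ketone enolate adds to the non-enolisable aldehyde and aldol 3 loses water by E1cB to the conjugated (E)-enone; the B-ring phenoxide is meta to the formyl group and does not deactivate it, the 2'-phenoxide chalcone stays open in strong base, and no stereocentre is formed.

**Step 2**
Reactants: 4 (E)-1-(2-hydroxy-3,4-dimethoxyphenyl)-3-(3-hydroxy-4,5-dimethoxyphenyl)prop-2-en-1-one
Product: 6 (2S)-2-(3-hydroxy-4,5-dimethoxyphenyl)-7,8-dimethoxy-2,3-dihydro-4H-chromen-4-one, via flavanone enol 5 (not isolated)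
Conditions: quinidine-derived bifunctional thiourea [N-3,5-(CF3)2C6H3-N'-(9-deoxy-epi-quinidin-9-yl)thiourea] (20 mol%), PhCl (0.05 M), 35 °C, dark, 72–120 h, stopped under chiral-HPLC control; SiO2 plug to remove catalyst (recover unreacted 4); recryst. EtOH/heptane or chiral SFC polish to ≥99% ee
Reagents that add atoms: none
Why: Proposed new method: enantioselective intramolecular oxa-Michael addition (chalcone–flavanone isomerisation) in which the quinuclidine nitrogen deprotonates the 2'-OH and breaks its hydrogen bond to the carbonyl while the thiourea N–H groups bind the s-cis enone carbonyl, so the phenoxide adds 6-endo-trig to the Si face of C-β inside a chiral ion pair and sets C2 as (S) before enol 5 tautomerises; the closest known reaction types are the cinchona-alkaloid-catalysed cyclisation of simple 2'-hydroxychalcones and the thiourea-catalysed oxa-Michael cyclisation of α-ester-activated 2'-hydroxychalcones, and what is new is the unactivated, electron-rich substrate carrying a second free phenol.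

**Compound list**
1 | 2'-hydroxy-3',4'-dimethoxyacetophenone [1-(2-hydroxy-3,4-dimethoxyphenyl)ethan-1-one] | CC(=O)c1ccc(OC)c(OC)c1O | starting material
2 | 3-hydroxy-4,5-dimethoxybenzaldehyde | COc1cc(C=O)cc(O)c1OC | starting material
3 | aldol adduct, racemic 3-hydroxy-1-(2-hydroxy-3,4-dimethoxyphenyl)-3-(3-hydroxy-4,5-dimethoxyphenyl)propan-1-one | COc1cc(C(O)CC(=O)c2ccc(OC)c(OC)c2O)cc(O)c1OC | intermediate
4 | (E)-1-(2-hydroxy-3,4-dimethoxyphenyl)-3-(3-hydroxy-4,5-dimethoxyphenyl)prop-2-en-1-one (free-phenol 2'-hydroxychalcone) | COc1cc(/C=C/C(=O)c2ccc(OC)c(OC)c2O)cc(O)c1OC | intermediate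
5 | flavanone enol, (2S)-2-(3-hydroxy-4,5-dimethoxyphenyl)-7,8-dimethoxy-2H-chromen-4-ol | COc1cc([C@@H]2C=C(O)c3ccc(OC)c(OC)c3O2)cc(O)c1OC | intermediate
6 | (2S)-2-(3-hydroxy-4,5-dimethoxyphenyl)-7,8-dimethoxy-2,3-dihydro-4H-chromen-4-one | COc1cc([C@@H]2CC(=O)c3ccc(OC)c(OC)c3O2)cc(O)c1OC | target

**Totals and risks**
Total step count: 2. Longest linear sequence: 2 steps (1 → 4 → 6). The route has only two steps, so both are ranked and there is no third step to list.

First, step 2 is the most likely to fail. The chalcone is unactivated and electron-rich, conversion is limited by the chalcone–flavanone equilibrium, the second free phenol can occupy the catalyst base, and the product racemises by retro-oxa-Michael if left with base. The fallback replaces asymmetric catalysis by resolution; it sets out from chalcone 4 and comes back at target 6. Chalcone 4 is cyclised without stereocontrol (NaOAc, EtOH, reflux) to the racemic flavanone F1. F1 is resolved by preparative chiral SFC (amylose tris(3,5-dimethylphenylcarbamate) phase, CO2/MeOH) to give 6. The unwanted (2R)-flavanone F2 is ring-opened with KOH/EtOH back to 4 and recycled.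

Second, step 1 may give a slow condensation, air oxidation of the electron-rich phenoxides or a low yield because the aldehyde phenol is unprotected. The fallback is a protecting-group detour; it sets out from aldehyde 2 and comes back at chalcone 4. Aldehyde 2 is treated with MOMCl and iPr2NEt in CH2Cl2 to give 3-(methoxymethoxy)-4,5-dimethoxybenzaldehyde F3. F3 is condensed with 1 (KOH, EtOH, rt) to the MOM-protected chalcone F4. Brief treatment of F4 with HCl in MeOH at 40 °C removes the MOM group and returns 4.

**Further compounds**
F1 | step 2 | racemic 2-(3-hydroxy-4,5-dimethoxyphenyl)-7,8-dimethoxy-2,3-dihydro-4H-chromen-4-one | COc1cc(C2CC(=O)c3ccc(OC)c(OC)c3O2)cc(O)c1OC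
F2 | step 2 | (2R)-2-(3-hydroxy-4,5-dimethoxyphenyl)-7,8-dimethoxy-2,3-dihydro-4H-chromen-4-one | COc1cc([C@H]2CC(=O)c3ccc(OC)c(OC)c3O2)cc(O)c1OC
F3 | step 1 | 3-(methoxymethoxy)-4,5-dimethoxybenzaldehyde | COCOc1cc(C=O)cc(OC)c1OC
F4 | step 1 | (E)-1-(2-hydroxy-3,4-dimethoxyphenyl)-3-[3-(methoxymethoxy)-4,5-dimethoxyphenyl]prop-2-en-1-one | COCOc1cc(/C=C/C(=O)c2ccc(OC)c(OC)c2O)cc(OC)c1OC
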